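**Plan**
1. The retrosynthesis first cuts the acyl C(=O)–Cα bond of the side-chain ester. That carbonyl carbon lies between the oxygen on C3 of the dihydrofuran ring and the sp2 α-carbon of a (Z)-trisubstituted alkene, so it can be a molecule of CO captured between alcohol 9 and (Z)-alkenyl iodide 13 in a three-component Pd alkoxycarbonylation.
2. Alcohol 9 is cut at O1–C2 of the dihydrofuran ring (phenoxide opening of a trans vinyl epoxide) and at the aryl–alkenyl bond (Suzuki coupling).
3. Forward: iodination and silylation of phenol 1, Suzuki coupling to diene 6, Shi epoxidation, fluoride-triggered closure of the dihydrofuran ring, then the carbonylative esterification as the last step.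
4. Stereochemistry: C3 (S) comes from the reagent-controlled Shi epoxidation and C2 (R) from SN2 inversion in the ring closure, which makes the ring trans. The Z alkene comes from α-iodination of crotonaldehyde and is carried with retention through palladium.

Key step: step 10

Remark: the SMILES is read as the trans-(2R,3S) dihydrobenzofuranyl ester of (Z)-2-(acetoxymethyl)but-2-enoic acid; the L-fructose-derived (ent-) Shi ketone is taken as purchasable.

Step 1
Reactants: 1 1-(4-hydroxy-2-methoxyphenyl)ethan-1-one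
Product: 2 1-(4-hydroxy-5-iodo-2-methoxyphenyl)ethan-1-one
Conditions: NIS (1.05 equiv), TsOH·H2O (10 mol %), MeCN, 0 °C to rt
Reagents that add atoms: N-iodosuccinimide, O=C1CCC(=O)N1I
Why: Electrophilic aromatic iodination under acidic conditions should go ortho to the free OH and para to OMe at C5, the position activated by both donors that is not flanked by two substituents.

Step 2
Reactants: 2 1-(4-hydroxy-5-iodo-2-methoxyphenyl)ethan-1-one
Product: 3 1-(5-iodo-2-methoxy-4-((triisopropylsilyl)oxy)phenyl)ethan-1-one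
Conditions: TIPSCl (1.2 equiv), imidazole (2.5 equiv), DMF, rt
Reagents that add atoms: chlorotriisopropylsilane, CC(C)[Si](Cl)(C(C)C)C(C)C
Why: Standard phenol silylation; the bulky TIPS ether should survive the basic Suzuki and Shi conditions and later serves as a latent phenoxide.

Step 3
Reactants: 4 2-methylbut-1-en-3-yne
Product: 5 (E)-4,4,5,5-tetramethyl-2-(3-methylbuta-1,3-dien-1-yl)-1,3,2-dioxaborolane
Conditions: HBpin (1.05 equiv), Cp2Zr(H)Cl (5 mol %), Et3N (10 mol %), neat, sealed tube, 50 °C
Reagents that add atoms: pinacolborane, CC1(C)OBOC1(C)C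
Why: Zirconocene-catalysed syn-hydroboration of the terminal alkyne places boron on the terminal carbon and should give the (E)-alkenylboronate, leaving the 1,1-disubstituted alkene alone.

Step 4
Reactants: 3 1-(5-iodo-2-methoxy-4-((triisopropylsilyl)oxy)phenyl)ethan-1-one, 5 (E)-4,4,5,5-tetramethyl-2-(3-methylbuta-1,3-dien-1-yl)-1,3,2-dioxaborolane
Product: 6 (E)-1-(2-methoxy-5-(3-methylbuta-1,3-dien-1-yl)-4-((triisopropylsilyl)oxy)phenyl)ethan-1-one
Conditions: Pd(dppf)Cl2·CH2Cl2 (5 mol %), K3PO4 (3 equiv), THF/H2O (10:1), 50 °C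
Reagents that add atoms: none
Why: Suzuki–Miyaura coupling of an aryl iodide with an alkenyl pinacol boronate proceeds with retention of the E geometry, and the mild base should keep the silyl ether on so that no free o-dienylphenol (prone to isomerise to a 2H-chromene) is formed.

Step 5
Reactants: 6 (E)-1-(2-methoxy-5-(3-methylbuta-1,3-dien-1-yl)-4-((triisopropylsilyl)oxy)phenyl)ethan-1-one
Product: 7 1-(2-methoxy-5-((2S,3S)-3-(prop-1-en-2-yl)oxiran-2-yl)-4-((triisopropylsilyl)oxy)phenyl)ethan-1-one
Conditions: ent-Shi ketone (L-fructose-derived, 30 mol %), Oxone (1.4 equiv), K2CO3, Bu4NHSO4 (5 mol %), MeCN/DMM–aq. Na2B4O7/Na2EDTA buffer (pH ca. 10.5), 0 °C; chromatography on Et3N-deactivated silica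
Reagents that add atoms: potassium peroxymonosulfate (Oxone), [K+].[O-]S(=O)(=O)OO
Why: Shi asymmetric epoxidation (chiral dioxirane, spiro transition state) is expected to take the electron-rich trans-disubstituted styrenyl alkene in preference to the 1,1-disubstituted terminal one, and the L-fructose-derived ketone should give the (S,S)-epoxide, the mirror image of the (R,R) sense known for the D-ketone with trans-β-substituted styrenes, which fixes C3.

Step 6
Reactants: 7 1-(2-methoxy-5-((2S,3S)-3-(prop-1-en-2-yl)oxiran-2-yl)-4-((triisopropylsilyl)oxy)phenyl)ethan-1-one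
Product: 9 1-((2R,3S)-3-hydroxy-6-methoxy-2-(prop-1-en-2-yl)-2,3-dihydrobenzofuran-5-yl)ethan-1-one, via epoxy phenolate 8 (not isolated)
Conditions: TBAF (1.1 equiv), THF, 0 °C to rt; aq. NH4Cl
Reagents that add atoms: none
Why: Fluoride desilylation releases phenoxide 8, which should open the epoxide at the allylic carbon by intramolecular SN2 attack (5-endo epoxide opening at a π-activated carbon, as in the closure of o-hydroxyaryl epoxides to 3-hydroxydihydrobenzofurans; attack at the benzylic carbon would need a four-membered ring), and inversion at that carbon turns the trans epoxide into the trans-(2R,3S) product with C3 untouched.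

Step 7
Reactants: 10 (E)-but-2-enal
Product: 11 (Z)-2-iodobut-2-enal
Conditions: I2 (1.5 equiv), K2CO3 (1.2 equiv), DMAP (20 mol %), THF/H2O (1:1), rt
Reagents that add atoms: iodine, II
Why: DMAP-catalysed α-iodination of an enal (conjugate addition, iodination of the enolate, E1cB loss of DMAP) should give the thermodynamic isomer with CHO trans to CH3, which is the Z iodide.

Step 8
Reactants: 11 (Z)-2-iodobut-2-enal
Product: 12 (Z)-2-iodobut-2-en-1-ol
Conditions: NaBH4, CeCl3·7H2O, MeOH, 0 °C
Reagents that add atoms: none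
Why: Luche 1,2-reduction of the aldehyde leaves the alkenyl iodide and its geometry untouched.

Step 9
Reactants: 12 (Z)-2-iodobut-2-en-1-ol
Product: 13 (Z)-2-iodobut-2-en-1-yl acetate
Conditions: Ac2O (1.5 equiv), pyridine, DMAP (cat.), CH2Cl2, 0 °C to rt
Reagents that add atoms: acetic anhydride, CC(=O)OC(C)=O
Why: Routine O-acetylation of a primary allylic alcohol.

Step 10
Reactants: 9 1-((2R,3S)-3-hydroxy-6-methoxy-2-(prop-1-en-2-yl)-2,3-dihydrobenzofuran-5-yl)ethan-1-one, 13 (Z)-2-iodobut-2-en-1-yl acetate (1.5 equiv)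
Product: 14 (2R,3S)-5-acetyl-6-methoxy-2-(prop-1-en-2-yl)-2,3-dihydrobenzofuran-3-yl (Z)-2-(acetoxymethyl)but-2-enoate
Conditions: Pd(OAc)2 (5 mol %), Xantphos (6 mol %), CO (1 atm), iPr2NEt (2 equiv), 4 Å MS, toluene, 60 °C; stopped when 9 is consumed
Reagents that add atoms: carbon monoxide, [C-]#[O+]
Why: Pd(0) inserts into the C(sp2)–I bond of 13 with retention, CO inserts into the alkenyl–Pd bond to form the acyl carbon–Cα bond, and base-assisted alcoholysis of the acyl-palladium by the C3–OH of 9 releases the ester and regenerates Pd(0), so alcohol, CO and alkenyl iodide are joined in one operation. The closest known reaction type is the alkoxycarbonylation of alkenyl iodides with alcohols, here run with the alcohol as the limiting component. No ring is closed and no stereocentre is formed: C2 and C3 keep their configuration because the C3–O bond is never broken, and the Z geometry is carried over from 13 because σ-alkenyl- and acyl-palladium species are configurationally stable, which avoids an activated angelic-type acid that isomerises to the E (tiglate-type) isomer. The step needs C–I insertion to win over ionisation of the three allylic C–O bonds present (the acetate of 13, the allylic acetate of the product and the allylic aryl ether C2–O1). This should be secured by the much faster C–I insertion, by keeping 13 in excess so that palladium rests as Pd(II), by a chelating ligand that leaves no free nucleophilic phosphine and by a hindered base that cannot add SN2′ to the product. Only one hydroxyl group is present, so the site of acylation is defined.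

**Compound list**
1 | 1-(4-hydroxy-2-methoxyphenyl)ethan-1-one | CC(=O)c1ccc(O)cc1OC | starting material
2 | 1-(4-hydroxy-5-iodo-2-methoxyphenyl)ethan-1-one | CC(=O)c1cc(I)c(O)cc1OC | intermediate
3 | 1-(5-iodo-2-methoxy-4-((triisopropylsilyl)oxy)phenyl)ethan-1-one | CC(=O)c1cc(I)c(O[Si](C(C)C)(C(C)C)C(C)C)cc1OC | intermediate
4 | 2-methylbut-1-en-3-yne | C=C(C)C#C | starting material
5 | (E)-4,4,5,5-tetramethyl-2-(3-methylbuta-1,3-dien-1-yl)-1,3,2-dioxaborolane | C=C(C)/C=C/B1OC(C)(C)C(C)(C)O1 | intermediate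
6 | (E)-1-(2-methoxy-5-(3-methylbuta-1,3-dien-1-yl)-4-((triisopropylsilyl)oxy)phenyl)ethan-1-one | CC(=O)c1cc(/C=C/C(C)=C)c(O[Si](C(C)C)(C(C)C)C(C)C)cc1OC | intermediate
7 | 1-(2-methoxy-5-((2S,3S)-3-(prop-1-en-2-yl)oxiran-2-yl)-4-((triisopropylsilyl)oxy)phenyl)ethan-1-one | CC(=O)c1cc([C@@H]2O[C@H]2C(C)=C)c(O[Si](C(C)C)(C(C)C)C(C)C)cc1OC | intermediate
8 | tetrabutylammonium 4-acetyl-5-methoxy-2-((2S,3S)-3-(prop-1-en-2-yl)oxiran-2-yl)phenolate | CC(=O)c1cc([C@@H]2O[C@H]2C(C)=C)c([O-])cc1OC.CCCC[N+](CCCC)(CCCC)CCCC | intermediate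
9 | 1-((2R,3S)-3-hydroxy-6-methoxy-2-(prop-1-en-2-yl)-2,3-dihydrobenzofuran-5-yl)ethan-1-one | C=C(C)[C@H]1Oc2cc(OC)c(C(C)=O)cc2[C@@H]1O | intermediate
10 | (E)-but-2-enal | C/C=C/C=O | starting material
11 | (Z)-2-iodobut-2-enal | C/C=C(\I)C=O | intermediate
12 | (Z)-2-iodobut-2-en-1-ol | C/C=C(\I)CO | intermediate
13 | (Z)-2-iodobut-2-en-1-yl acetate | C/C=C(\I)COC(C)=O | intermediate
14 | (2R,3S)-5-acetyl-6-methoxy-2-(prop-1-en-2-yl)-2,3-dihydrobenzofuran-3-yl (Z)-2-(acetoxymethyl)but-2-enoate | C=C(C)[C@H]1Oc2cc(OC)c(C(C)=O)cc2[C@@H]1OC(=O)/C(=C\C)COC(C)=O | target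

**Count**
Total steps: 10. Longest linear sequence: 6 steps (1, 2, 4, 5, 6, 10).

**Steps most likely to fail**

Step 5. The dioxirane may show poor site selectivity between the styrenyl and the terminal 1,1-disubstituted alkene of the conjugated diene, or over-oxidise. The fallback sets out from 3 and removes the second alkene during the oxidation. Heck coupling of 3 with 2-methylbut-3-en-2-ol (Pd(OAc)2, P(o-tol)3, Et3N, DMF, 80 °C) should give (E)-1-(5-(3-hydroxy-3-methylbut-1-en-1-yl)-2-methoxy-4-((triisopropylsilyl)oxy)phenyl)ethan-1-one F1. Shi epoxidation of its only alkene with the same ent-ketone should give 1-(5-((2S,3R)-3-(2-hydroxypropan-2-yl)oxiran-2-yl)-2-methoxy-4-((triisopropylsilyl)oxy)phenyl)ethan-1-one F2. Dehydration of the tertiary alcohol with Burgess reagent (toluene, 50 °C) toward a methyl group would then come back to the route at 7.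

Step 6. The 5-endo attack of the phenoxide may be slow, and the electron-rich benzylic C–O bond may ionise instead, with loss of configuration at C3 or decomposition. The fallback sets out from 6, closes the ring by π-allyl substitution and corrects C3 afterwards. Epoxidation of 6 with the D-fructose-derived Shi ketone should give the enantiomeric epoxide 1-(2-methoxy-5-((2R,3R)-3-(prop-1-en-2-yl)oxiran-2-yl)-4-((triisopropylsilyl)oxy)phenyl)ethan-1-one F3. Desilylation with TBAF buffered by AcOH (THF, 0 °C) should free 1-(4-hydroxy-2-methoxy-5-((2R,3R)-3-(prop-1-en-2-yl)oxiran-2-yl)phenyl)ethan-1-one F4 without a naked phenoxide. Pd(PPh3)4 (5 mol %, THF, rt) should ionise the vinyl epoxide and close the ring by O-attack anti to palladium, with net retention at C2, to the cis alcohol 1-((2R,3R)-3-hydroxy-6-methoxy-2-(prop-1-en-2-yl)-2,3-dihydrobenzofuran-5-yl)ethan-1-one F5. Mitsunobu inversion at C3 (4-nitrobenzoic acid, PPh3, DIAD, THF, 0 °C) should give (2R,3S)-5-acetyl-6-methoxy-2-(prop-1-en-2-yl)-2,3-dihydrobenzofuran-3-yl 4-nitrobenzoate F6. Methanolysis (K2CO3, MeOH, 0 °C) would come back to the route at 9.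

Step 10. Alcoholysis of the acyl-palladium by the hindered secondary alcohol may be slow. Pd(0) may then ionise an allylic C–O bond (acetate of 13, allylic acetate of the product, aryl ether C2–O1), with scrambling of alkene geometry or of C2. The fallback sets out from 12, makes the same acyl C–Cα bond by carbonylation on the small fragment alone, and joins it to 9 without palladium. Silylation of 12 (TBSCl, imidazole, DMF) should give (Z)-tert-butyl((2-iodobut-2-en-1-yl)oxy)dimethylsilane F7. Hydroxycarbonylation (Pd(OAc)2, dppf, CO 1 atm, H2O, Et3N, DMF, 50 °C) should give (Z)-2-(((tert-butyldimethylsilyl)oxy)methyl)but-2-enoic acid F8. Yamaguchi esterification with 9 (2,4,6-trichlorobenzoyl chloride, Et3N, toluene, rt; then 9 and a minimum of DMAP, rt) should give (2R,3S)-5-acetyl-6-methoxy-2-(prop-1-en-2-yl)-2,3-dihydrobenzofuran-3-yl (Z)-2-(((tert-butyldimethylsilyl)oxy)methyl)but-2-enoate F9. Desilylation with HF·pyridine (THF/pyridine, 0 °C) should give (2R,3S)-5-acetyl-6-methoxy-2-(prop-1-en-2-yl)-2,3-dihydrobenzofuran-3-yl (Z)-2-(hydroxymethyl)but-2-enoate F10. Acetylation (Ac2O, pyridine, no DMAP, 0 °C) would come back to the route at 14.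

**Further compounds**
F1 | step 5 | (E)-1-(5-(3-hydroxy-3-methylbut-1-en-1-yl)-2-methoxy-4-((triisopropylsilyl)oxy)phenyl)ethan-1-one | CC(=O)c1cc(/C=C/C(C)(C)O)c(O[Si](C(C)C)(C(C)C)C(C)C)cc1OC
F2 | step 5 | 1-(5-((2S,3R)-3-(2-hydroxypropan-2-yl)oxiran-2-yl)-2-methoxy-4-((triisopropylsilyl)oxy)phenyl)ethan-1-one | CC(=O)c1cc([C@@H]2O[C@H]2C(C)(C)O)c(O[Si](C(C)C)(C(C)C)C(C)C)cc1OC
F3 | step 6 | 1-(2-methoxy-5-((2R,3R)-3-(prop-1-en-2-yl)oxiran-2-yl)-4-((triisopropylsilyl)oxy)phenyl)ethan-1-one | CC(=O)c1cc([C@H]2O[C@@H]2C(C)=C)c(O[Si](C(C)C)(C(C)C)C(C)C)cc1OC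
F4 | step 6 | 1-(4-hydroxy-2-methoxy-5-((2R,3R)-3-(prop-1-en-2-yl)oxiran-2-yl)phenyl)ethan-1-one | CC(=O)c1cc([C@H]2O[C@@H]2C(C)=C)c(O)cc1OC
F5 | step 6 | 1-((2R,3R)-3-hydroxy-6-methoxy-2-(prop-1-en-2-yl)-2,3-dihydrobenzofuran-5-yl)ethan-1-one | C=C(C)[C@H]1Oc2cc(OC)c(C(C)=O)cc2[C@H]1O
F6 | step 6 | (2R,3S)-5-acetyl-6-methoxy-2-(prop-1-en-2-yl)-2,3-dihydrobenzofuran-3-yl 4-nitrobenzoate | C=C(C)[C@H]1Oc2cc(OC)c(C(C)=O)cc2[C@@H]1OC(=O)c1ccc(cc1)[N+](=O)[O-]
F7 | step 10 | (Z)-tert-butyl((2-iodobut-2-en-1-yl)oxy)dimethylsilane | C/C=C(\I)CO[Si](C)(C)C(C)(C)C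
F8 | step 10 | (Z)-2-(((tert-butyldimethylsilyl)oxy)methyl)but-2-enoic acid | C/C=C(\C(=O)O)CO[Si](C)(C)C(C)(C)C
F9 | step 10 | (2R,3S)-5-acetyl-6-methoxy-2-(prop-1-en-2-yl)-2,3-dihydrobenzofuran-3-yl (Z)-2-(((tert-butyldimethylsilyl)oxy)methyl)but-2-enoate | C=C(C)[C@H]1Oc2cc(OC)c(C(C)=O)cc2[C@@H]1OC(=O)/C(=C\C)CO[Si](C)(C)C(C)(C)C
F10 | step 10 | (2R,3S)-5-acetyl-6-methoxy-2-(prop-1-en-2-yl)-2,3-dihydrobenzofuran-3-yl (Z)-2-(hydroxymethyl)but-2-enoate | C=C(C)[C@H]1Oc2cc(OC)c(C(C)=O)cc2[C@@H]1OC(=O)/C(=C\C)CO
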